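**Plan**

- Retrosynthetic cuts: the C11–O(aryl) bond (Mitsunobu with umbelliferone), then the C8–CH3 bond (alkenyl triflate coupling), then C10–CH3 and C9–C11 together (methyl cuprate addition to a ring B enone, enolate capture by formaldehyde).
- Enabling feature: in ring B, C10 (ring-fusion carbon with the angular methyl) and C9 (carrying C11) are the β- and α-carbons of a carbonyl placed at C8, the carbon that ends as the methyl-bearing end of the C7=C8 alkene.
- No ring is closed: ring A (C1–C5, C10) is the saturated ring and ring B (C5–C10) the anisole ring of 6-methoxy-2-tetralone, unmasked by Birch reduction. Forward order: C4 gem-dimethylation, C3 reduction, Birch/hydrolysis, key step, C8 methyl, C11–OH, aryl ether, C3 ketone.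
- Stereochemistry: C3 (Corey–Bakshi–Shibata reduction) is the only reagent-controlled centre and serves as a relay. It sets C5 by equilibration of the enone; C5 with the C4 methyls sets C10 (cis fusion) in the cuprate addition; C9 is set last by hydroboration of a C9=C11 methylene from the convex face; C3 is finally oxidised to the ketone.

Key step: step 6

Remark: drimane numbering is used (C3 oxygenated, C4 gem-dimethyl, C5–H and C10–CH3 at the ring fusion, C12 = methyl on C8, C9 bearing C11H2–OAr) and β is the face of the C10 methyl; the target SMILES is read as the cis-fused decalin with H-5 and H-9 both β (C11 α).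

**Route**

Step 1
Reactants: 1 6-methoxy-3,4-dihydronaphthalen-2(1H)-one; 2 iodomethane
Product: 3 6-methoxy-1,1-dimethyl-3,4-dihydronaphthalen-2(1H)-one
Conditions: KOtBu (2.5 equiv), MeI (3 equiv), THF, 0 °C to rt
Reagents that add atoms: iodomethane, CI
Why: Double enolate C-alkylation: the benzylic C1 position between the arene and the carbonyl is the more acidic α-site of a 2-tetralone, so both methyl groups enter there and install the future C4 gem-dimethyl group without creating a stereocentre.

Step 2
Reactants: 3 6-methoxy-1,1-dimethyl-3,4-dihydronaphthalen-2(1H)-one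
Product: 4 (2R)-6-methoxy-1,1-dimethyl-1,2,3,4-tetrahydronaphthalen-2-ol
Conditions: (S)-2-methyl-CBS-oxazaborolidine (10 mol%), BH3·SMe2, THF, −20 °C; MeOH quench
Reagents that add atoms: none
Why: Corey–Bakshi–Shibata reduction: the oxazaborolidine–borane complex binds the ketone with the quaternary C1 as the large and the C3 methylene as the small substituent, so the (S)-catalyst should deliver hydride to the face that gives the (2R)-alcohol, the single reagent-controlled stereocentre from which all others are relayed.

Step 3
Reactants: 4 (2R)-6-methoxy-1,1-dimethyl-1,2,3,4-tetrahydronaphthalen-2-ol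
Product: 5 tert-butyl{[(2R)-6-methoxy-1,1-dimethyl-1,2,3,4-tetrahydronaphthalen-2-yl]oxy}dimethylsilane
Conditions: TBSOTf, 2,6-lutidine, CH2Cl2, 0 °C
Reagents that add atoms: tert-butyldimethylsilyl triflate, CC(C)(C)[Si](C)(C)OS(=O)(=O)C(F)(F)F
Why: Silylation of a hindered neopentyl-type secondary alcohol with the silyl triflate and a non-nucleophilic base; the tert-butyldimethylsilyl ether is chosen because it survives dissolving metal, methoxide, the cuprate, the amide base, the Grignard reagent and alkaline peroxide.

Step 4
Reactants: 5 tert-butyl{[(2R)-6-methoxy-1,1-dimethyl-1,2,3,4-tetrahydronaphthalen-2-yl]oxy}dimethylsilane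
Product: 6 tert-butyl{[(2R)-6-methoxy-1,1-dimethyl-1,2,3,4,5,8-hexahydronaphthalen-2-yl]oxy}dimethylsilane (enol ether C6=C7; tetrasubstituted alkene C4a=C8a)
Conditions: Li, NH3 (l), THF, t-BuOH, −78 to −33 °C
Reagents that add atoms: none
Why: Birch reduction of the anisole ring: the radical anion is protonated at the two unsubstituted, para-related positions, leaving the methoxy group and both ring-fusion carbons on double bonds (1-methoxycyclohexa-1,4-diene pattern); the aliphatic silyl ether and the C3 stereocentre are inert.

Step 5
Reactants: 6 tert-butyl{[(2R)-6-methoxy-1,1-dimethyl-1,2,3,4,5,8-hexahydronaphthalen-2-yl]oxy}dimethylsilane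
Product: 8 (4aS,6R)-6-[(tert-butyldimethylsilyl)oxy]-5,5-dimethyl-4,4a,5,6,7,8-hexahydronaphthalen-2(3H)-one (drimane numbering: C8 ketone; C9=C10; H-5 β; 3α-OTBS), via β,γ-enone 7 (not isolated)
Conditions: (CO2H)2, THF/MeOH/H2O, rt; then NaOMe (0.2 equiv), MeOH, rt; chromatography, minor C5 epimer returned to NaOMe/MeOH
Reagents that add atoms: water, O
Why: Enol ether hydrolysis under oxalic acid (which leaves the silyl ether intact) gives β,γ-enone 7, and methoxide moves the double bond into conjugation through the extended dienolate (base-mediated enone isomerisation), so that C5 is protonated under thermodynamic control and the epimer with the C3 silyloxy group equatorial on the only chair open to ring A (H-5 cis to H-3) should predominate; the preference is expected to be modest, the two C5 epimers are diastereomers separable on silica, and the minor one is returned to the methoxide equilibration.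

Step 6
Reactants: 8 (4aS,6R)-6-[(tert-butyldimethylsilyl)oxy]-5,5-dimethyl-4,4a,5,6,7,8-hexahydronaphthalen-2(3H)-one; 9 formaldehyde (monomeric gas from cracked paraformaldehyde)
Product: 11 cis-fused hydroxymethyl ketone 6-[(tert-butyldimethylsilyl)oxy]-1-(hydroxymethyl)-5,5,8a-trimethyloctahydronaphthalen-2(1H)-one (5β-H; 10β-CH3; 3α-OTBS; C11 on C9 expected β), via lithium enolate 10 (not isolated)
Conditions: CuI, MeLi (2 equiv), Et2O, 0 °C; 8, −20 to 0 °C; then THF, −78 °C, CH2O (g); aq NH4Cl
Reagents that add atoms: lithium dimethylcuprate, [Li+].C[Cu-]C; formaldehyde, C=O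
Why: The soft dimethylcuprate adds in 1,4-fashion to the C8 enone and transfers one methyl to C10, and the lithium enolate 10 left behind is hydroxymethylated at C9 by monomeric formaldehyde, the closest known reaction type being the addition of Me2CuLi to octalones substituted at the ring-fusion β-carbon with aldol capture of the enolate by formaldehyde. No ring closes; the step forms the C10–CH3 and C9–C11 bonds in one flask. The C10 centre is controlled by C5: the C9=C10 double bond holds ring A in the chair with H-5 axial on the β face, C4 with its axial methyl group lies on the α face and would be 1,3-diaxial to an incoming α-methyl, so the methyl group enters β, cis to H-5, and the ring fusion becomes cis. The C9 centre is controlled by the shape of the cis-fused enolate: its α face is the concave one (under ring A in one chair, eclipsed by the axial C10–C1 bond in the other), so formaldehyde is expected on the β face, cis to the new methyl group, as drawn for 11. That C9 configuration is the opposite of the target's and is not carried on, since step 7 makes C9 trigonal and step 10 sets it by hydrogen delivery to the same convex face. The step therefore needs only 1,4- over 1,2-selectivity (given by the cuprate), β-face selectivity at C10 (given by C5–H and the C4 gem-dimethyl group) and clean mono-C-hydroxymethylation (given by the regiospecific lithium enolate, low temperature and excess gaseous formaldehyde).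

Step 7
Reactants: 11 cis-fused hydroxymethyl ketone
Product: 13 cis-fused 6-[(tert-butyldimethylsilyl)oxy]-5,5,8a-trimethyl-1-methylideneoctahydronaphthalen-2(1H)-one (C8 ketone; C9=C11 methylene; 5β-H; 10β-CH3; 3α-OTBS), via C11 mesylate 12 (not isolated)
Conditions: MsCl, Et3N, CH2Cl2, 0 °C; then DBU, rt
Reagents that add atoms: none
Why: Mesylation of the primary alcohol followed by E1cB elimination through the C8 enolate gives the exocyclic enone; this turns C9 trigonal on purpose, so that both C9 epimers of 11 converge, the C11 oxygen needs no protecting group and C7 becomes the only enolisable position for the next step.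

Step 8
Reactants: 13 cis-fused α-methylene ketone
Product: 14 cis-fused 6-[(tert-butyldimethylsilyl)oxy]-5,5,8a-trimethyl-1-methylidene-1,4,4a,5,6,7,8,8a-octahydronaphthalen-2-yl trifluoromethanesulfonate (C7=C8–OTf; C9=C11)
Conditions: KN(SiMe3)2, THF, −78 °C (slow addition of 13 to the base); PhNTf2, −78 to 0 °C
Reagents that add atoms: N-phenylbis(trifluoromethanesulfonimide), O=S(=O)(N(c1ccccc1)S(=O)(=O)C(F)(F)F)C(F)(F)F
Why: Enol triflate formation: the hindered amide base removes a C7 proton (the sole α-hydrogens left) at low temperature and the cross-conjugated potassium dienolate is O-sulfonylated by PhNTf2, so the position of the triflate is unambiguous; slow addition of 13 to excess base keeps enolate and enone from meeting.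

Step 9
Reactants: 14 dienyl triflate
Product: 15 cis-fused tert-butyldimethylsilyl ether of 2,5,5,8a-tetramethyl-1-methylidene-1,4,4a,5,6,7,8,8a-octahydronaphthalen-6-ol (C7=C8 with C12 methyl; C9=C11; 5β-H; 10β-CH3; 3α-OTBS)
Conditions: Fe(acac)3 (5 mol%), MeMgBr, THF/NMP, −30 to 0 °C
Reagents that add atoms: methylmagnesium bromide, C[Mg]Br
Why: Iron-catalysed cross-coupling of an alkenyl triflate with a methyl Grignard reagent (Kumada-type coupling under Fe(acac)3 catalysis) exchanges the triflate for the C12 methyl group without moving either double bond and is fast enough at low temperature to leave the silyl ether untouched.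

Step 10
Reactants: 15 cis-fused diene
Product: 17 cis-fused [6-[(tert-butyldimethylsilyl)oxy]-2,5,5,8a-tetramethyl-1,4,4a,5,6,7,8,8a-octahydronaphthalen-1-yl]methanol (C7=C8; H-5 β; CH3-10 β; H-9 β; C11–OH α; 3α-OTBS), via B-alkyl-9-BBN adduct 16 (not isolated)
Conditions: 9-BBN, THF, 0 to 50 °C; then aq NaOH, H2O2, 0 °C to rt
Reagents that add atoms: hydrogen peroxide, OO
Why: Hydroboration–oxidation: 9-BBN adds to the 1,1-disubstituted C9=C11 alkene far faster than to the trisubstituted C7=C8 alkene and places boron on the terminal C11, while hydrogen is delivered to C9 from the convex β face of the cis-fused bicycle (on the α face the approach runs under ring A or eclipses the axial C10–C1 bond), which sets H-9 β and C11 α as in the target; peroxide oxidation replaces boron by oxygen with retention.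

Step 11
Reactants: 17 cis-fused homoallylic alcohol; 18 umbelliferone (7-hydroxy-2H-chromen-2-one)
Product: 19 7-{[cis-fused 6-[(tert-butyldimethylsilyl)oxy]-2,5,5,8a-tetramethyl-1,4,4a,5,6,7,8,8a-octahydronaphthalen-1-yl]methoxy}-2H-chromen-2-one (H-5 β; CH3-10 β; H-9 β; 3α-OTBS)
Conditions: PPh3, DIAD, THF, 0 °C to rt
Reagents that add atoms: umbelliferone, O=c1ccc2ccc(O)cc2o1
Why: Mitsunobu etherification: the phosphonium-activated primary C11 hydroxyl is displaced by the acidic 7-hydroxyl of umbelliferone (phenol pKa near 8), no stereocentre is touched, and the neutral conditions avoid the base-induced elimination toward diene 15 that a sulfonate displacement would risk.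

Step 12
Reactants: 19 silyl-protected aryl ether
Product: 20 7-{[cis-fused 6-hydroxy-2,5,5,8a-tetramethyl-1,4,4a,5,6,7,8,8a-octahydronaphthalen-1-yl]methoxy}-2H-chromen-2-one (3α-OH; H-5 β; CH3-10 β; H-9 β)
Conditions: HF·pyridine, THF/pyridine, 0 °C to rt
Reagents that add atoms: none
Why: Fluoride-driven cleavage of the hindered secondary silyl ether (formation of the strong Si–F bond); buffered HF·pyridine is chosen over basic fluoride to spare the coumarin lactone, and neither the aryl ether nor the trisubstituted alkene reacts.

Step 13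
Reactants: 20 C3 alcohol
Product: 21 target, 7-{[cis-fused 2,5,5,8a-tetramethyl-6-oxo-1,4,4a,5,6,7,8,8a-octahydronaphthalen-1-yl]methoxy}-2H-chromen-2-one (H-5 β; CH3-10 β; H-9 β; C11 α)
Conditions: Dess–Martin periodinane, NaHCO3, CH2Cl2, rt
Reagents that add atoms: none
Why: Dess–Martin oxidation of the secondary alcohol to the C3 ketone under buffered, non-epimerising conditions; the relay stereocentre at C3 disappears and the flanking C4 is quaternary, so no stereocentre of the target is at risk.

**Compound list**

1 | 6-methoxy-3,4-dihydronaphthalen-2(1H)-one (6-methoxy-2-tetralone) | COc1ccc2c(c1)CCC(=O)C2 | starting material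
2 | iodomethane | CI | starting material
3 | 6-methoxy-1,1-dimethyl-3,4-dihydronaphthalen-2(1H)-one | COc1ccc2c(c1)CCC(=O)C2(C)C | intermediate
4 | (2R)-6-methoxy-1,1-dimethyl-1,2,3,4-tetrahydronaphthalen-2-ol | COc1ccc2c(c1)CC[C@@H](O)C2(C)C | intermediate
5 | tert-butyl{[(2R)-6-methoxy-1,1-dimethyl-1,2,3,4-tetrahydronaphthalen-2-yl]oxy}dimethylsilane | COc1ccc2c(c1)CC[C@@H](O[Si](C)(C)C(C)(C)C)C2(C)C | intermediate
6 | tert-butyl{[(2R)-6-methoxy-1,1-dimethyl-1,2,3,4,5,8-hexahydronaphthalen-2-yl]oxy}dimethylsilane | COC1=CCC2=C(C1)CC[C@@H](O[Si](C)(C)C(C)(C)C)C2(C)C | intermediate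
7 | (6R)-6-[(tert-butyldimethylsilyl)oxy]-5,5-dimethyl-3,4,5,6,7,8-hexahydronaphthalen-2(1H)-one (β,γ-enone, not isolated) | O=C1CCC2=C(C1)CC[C@@H](O[Si](C)(C)C(C)(C)C)C2(C)C | intermediate
8 | (4aS,6R)-6-[(tert-butyldimethylsilyl)oxy]-5,5-dimethyl-4,4a,5,6,7,8-hexahydronaphthalen-2(3H)-one | O=C1C=C2CC[C@@H](O[Si](C)(C)C(C)(C)C)C(C)(C)[C@H]2CC1 | intermediate
9 | formaldehyde (from paraformaldehyde) | C=O | starting material
10 | lithium C8–C9 enolate of the cis-fused 10β-methyl ketone (not isolated) | [Li]OC1=C[C@@]2(C)CC[C@@H](O[Si](C)(C)C(C)(C)C)C(C)(C)[C@H]2CC1 | intermediate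
11 | cis-fused 6-[(tert-butyldimethylsilyl)oxy]-1-(hydroxymethyl)-5,5,8a-trimethyloctahydronaphthalen-2(1H)-one (5β-H, 10β-CH3, 3α-OTBS, C11 drawn β; C9 configuration immaterial for the route) | O=C1CC[C@@H]2C(C)(C)[C@H](O[Si](C)(C)C(C)(C)C)CC[C@]2(C)[C@H]1CO | intermediate
12 | C11 methanesulfonate of 11 (not isolated) | O=C1CC[C@@H]2C(C)(C)[C@H](O[Si](C)(C)C(C)(C)C)CC[C@]2(C)[C@H]1COS(C)(=O)=O | intermediate
13 | cis-fused 6-[(tert-butyldimethylsilyl)oxy]-5,5,8a-trimethyl-1-methylideneoctahydronaphthalen-2(1H)-one | O=C1CC[C@@H]2C(C)(C)[C@H](O[Si](C)(C)C(C)(C)C)CC[C@]2(C)C1=C | intermediate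
14 | cis-fused 6-[(tert-butyldimethylsilyl)oxy]-5,5,8a-trimethyl-1-methylidene-1,4,4a,5,6,7,8,8a-octahydronaphthalen-2-yl trifluoromethanesulfonate | O=S(=O)(OC1=CC[C@@H]2C(C)(C)[C@H](O[Si](C)(C)C(C)(C)C)CC[C@]2(C)C1=C)C(F)(F)F | intermediate
15 | cis-fused tert-butyldimethylsilyl ether of 2,5,5,8a-tetramethyl-1-methylidene-1,4,4a,5,6,7,8,8a-octahydronaphthalen-6-ol | CC1=CC[C@@H]2C(C)(C)[C@H](O[Si](C)(C)C(C)(C)C)CC[C@]2(C)C1=C | intermediate
16 | B-(C11-alkyl)-9-borabicyclo[3.3.1]nonane adduct of 15 (not isolated) | CC1=CC[C@@H]2C(C)(C)[C@H](O[Si](C)(C)C(C)(C)C)CC[C@]2(C)[C@@H]1CB1C2CCCC1CCC2 | intermediate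
17 | cis-fused [6-[(tert-butyldimethylsilyl)oxy]-2,5,5,8a-tetramethyl-1,4,4a,5,6,7,8,8a-octahydronaphthalen-1-yl]methanol (H-5, CH3-10, H-9 all β) | CC1=CC[C@@H]2C(C)(C)[C@H](O[Si](C)(C)C(C)(C)C)CC[C@]2(C)[C@@H]1CO | intermediate
18 | umbelliferone (7-hydroxy-2H-chromen-2-one) | O=c1ccc2ccc(O)cc2o1 | starting material
19 | umbelliferyl ether of 17 | CC1=CC[C@@H]2C(C)(C)[C@H](O[Si](C)(C)C(C)(C)C)CC[C@]2(C)[C@@H]1COc1ccc2ccc(=O)oc2c1 | intermediate
20 | 3α-alcohol (desilylated 19) | CC1=CC[C@@H]2C(C)(C)[C@H](O)CC[C@]2(C)[C@@H]1COc1ccc2ccc(=O)oc2c1 | intermediate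
21 | 7-{[cis-fused 2,5,5,8a-tetramethyl-6-oxo-1,4,4a,5,6,7,8,8a-octahydronaphthalen-1-yl]methoxy}-2H-chromen-2-one (H-5, CH3-10, H-9 all β) | CC1=CC[C@@H]2C(C)(C)C(=O)CC[C@]2(C)[C@@H]1COc1ccc2ccc(=O)oc2c1 | target

**Step count and risks**

Total steps: 13. Longest linear sequence: 13 steps (from 1 to 21).

Risk 1, step 10. The borane may engage the conjugated diene only sluggishly, may also attack the ring alkene, or may deliver hydrogen to C9 with too little preference for the β face. The fallback replaces kinetic by thermodynamic control at C9; it sets out from 11 and returns at 17. Ketone 11 is silylated (Et3SiCl, imidazole) to the C11 triethylsilyl ether F1. DBU in toluene then equilibrates C9, which is α to the C8 carbonyl, toward the epimeric triethylsilyl ether F2, whose C11 is equatorial and trans to the C10 methyl in the chair that keeps C4 equatorial on ring B; the epimers are separated and the other one is re-equilibrated. KN(SiMe3)2 and PhNTf2 give the C7=C8 enol triflate F3 by kinetic deprotonation at the C7 methylene, Fe(acac)3/MeMgBr gives the C8-methyl alkene triethylsilyl ether F4, and PPTS in MeOH removes the primary silyl group selectively to leave 17.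

Risk 2, step 8. The amide base or the dienolate may add to the exposed methylene terminus of 13, so that oligomers form instead of the triflate. The fallback brings the C12 methyl in as a nucleophile; it sets out from 13 and returns at 15, bypassing 14 and step 9. MeLi/CeCl3 (1,2-addition of the organocerium reagent, THF, −78 °C) gives the tertiary allylic alcohol F5, and dehydration toward C7 with Burgess reagent in warm toluene gives diene 15.

Risk 3, step 6. Capture of the copper-containing enolate by formaldehyde gas may be incomplete (proton quench, polymerisation of formaldehyde, or a second hydroxymethylation at C7 after enolate equilibration). The fallback separates the two bond formations; it sets out from 8 and returns at 11. Me2CuLi in the presence of Me3SiCl (accelerated conjugate addition with O-silylation in the same flask) gives the trimethylsilyl enol ether F6, which is isolated; Yb(OTf)3-catalysed hydroxymethylation with aqueous formaldehyde in THF (Mukaiyama-type aldol in water) then gives 11.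

**Further compounds**

F1 | step 10 | C11 triethylsilyl ether of 11 (C11 β) | O=C1CC[C@@H]2C(C)(C)[C@H](O[Si](C)(C)C(C)(C)C)CC[C@]2(C)[C@H]1CO[Si](CC)(CC)CC
F2 | step 10 | C9 epimer of F1 (C11 α, H-9 β) | O=C1CC[C@@H]2C(C)(C)[C@H](O[Si](C)(C)C(C)(C)C)CC[C@]2(C)[C@@H]1CO[Si](CC)(CC)CC
F3 | step 10 | C7=C8 enol triflate of F2 | O=S(=O)(OC1=CC[C@@H]2C(C)(C)[C@H](O[Si](C)(C)C(C)(C)C)CC[C@]2(C)[C@@H]1CO[Si](CC)(CC)CC)C(F)(F)F
F4 | step 10 | C11 triethylsilyl ether of 17 | CC1=CC[C@@H]2C(C)(C)[C@H](O[Si](C)(C)C(C)(C)C)CC[C@]2(C)[C@@H]1CO[Si](CC)(CC)CC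
F5 | step 8 | cis-fused tertiary allylic alcohol, 6-[(tert-butyldimethylsilyl)oxy]-2,5,5,8a-tetramethyl-1-methylidenedecahydronaphthalen-2-ol (C8 configuration immaterial) | C[C@@]1(O)CC[C@@H]2C(C)(C)[C@H](O[Si](C)(C)C(C)(C)C)CC[C@]2(C)C1=C
F6 | step 6 | trimethylsilyl enol ether (C8–OSiMe3, C8=C9) of the cis-fused 10β-methyl ketone | C[Si](C)(C)OC1=C[C@@]2(C)CC[C@@H](O[Si](C)(C)C(C)(C)C)C(C)(C)[C@H]2CC1
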